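## The problem

The target 17 is a 2-arylchroman (flavan). Benzene ring A is fused to a saturated pyran ring through C4a and C8a, and ring B is attached at C2, the only stereocentre, which must be (S). With no second stereocentre to relay configuration, C2 has to be set by a chiral catalyst and then guarded. It is a benzylic ether carbon whose ring B carries a para oxygen (O4'), so it can ionise under acid or open through a quinone methide once O4' is a free phenoxide. Ring A carries OMe at C6, OH at C7 and a prenyl group at C8; ring B carries a prenyl group at C2' and a catechol at C3'/C4'. Two carbon chains must therefore be placed at the most crowded positions, and three phenols must be told apart from one methyl ether. The catechol is oxidised easily in base and air, each prenyl group sits ortho to a phenol and cyclises to a 2,2-dimethylchroman under acid, and the trisubstituted alkenes forbid late hydrogenation. The opening is that the two side chains are identical: each ends in a C2''=C3'' alkene with two methyl groups on C3'', so C1''–C2'' is an allyl group short of its terminus. Each allyl group stands ortho to a phenolic oxygen (O7 for C8, O3' for C2') whose other ortho carbon is blocked (C6 by OMe, C4' by oxygen), so it can be moved from oxygen to carbon without ambiguity and capped afterwards.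

## Retrosynthesis

**17 ⇒ 16.** The three phenolic O–H bonds are traced back to O–acetyl bonds. Acetates come off by basic methanolysis, the one deprotection that needs neither acid (fatal next to ortho-prenyl phenols) nor reduction. The triacetate 16 is no simpler than 17 in skeleton, but it is stable to air and to ruthenium.

**16 ⇒ 14 + 15.** Both C2''=C3'' double bonds are cut, which turns each prenyl group into an allyl group and an isopropylidene donor, 2-methyl-2-butene 15. The neighbouring options are weaker: direct C-prenylation of the phenols gives O/C and positional mixtures, and rearrangement of prenyl ethers puts a 1,1-dimethylallyl group on the ortho carbon. The precursor 14 carries only two plain, identical terminal alkenes. The forward reaction must exchange both termini completely without moving the double bonds.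

**14 ⇒ 13 ⇒ 12.** Three O–acetyl bonds and then one methoxymethyl acetal bond at O4' are cut. The acetal is removed at the allyl stage because ortho-allylphenols tolerate dilute acid far better than ortho-prenylphenols. The forward steps need only mild acid, then exhaustive acylation.

**12 ⇒ 11.** The C8–C1'' and C2'–C1'' bonds are cut and the allyl groups returned to O7 and O3'. A double aromatic Claisen rearrangement is preferred over any electrophilic or organometallic allylation because the position is dictated by the oxygen: C8 and C2' are the only free ortho carbons. Compound 11 has no carbon substituent on either arene beyond the flavan skeleton. The forward step needs about 195 °C, so O4' must carry a group that neither migrates nor leaves (the methoxymethyl ether).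

**11 ⇒ 10.** The O1–C8a bond is cut, giving an open-chain (S)-alcohol with bromine at the future C8a. The alternative cut at C2–O1, closed by SN2 with inversion, would make and break a bond at the easily ionised benzylic carbon. The aryl-oxygen cut leaves C2 untouched. The forward reaction is a copper-catalysed intramolecular etherification on an electron-rich aryl bromide.

**10 ⇒ 9 ⇒ 8.** The C2–H bond is cut (carbinol back to the aryl ketone 9), then the C3–H/C4–H bonds (back to the enone 8). Catalyst-controlled transfer hydrogenation is chosen over a borane-based oxazaborolidine reduction because borane would hydroborate the allyl ethers. Conjugate reduction by copper hydride is chosen over catalytic hydrogenation for the same reason. Both steps must spare two terminal alkenes and an aryl bromide.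

**8 ⇒ 6 + 3.** The C3=C4 bond is cut by a Claisen–Schmidt disconnection into methyl ketone 6 (ring B, C2, C3) and aldehyde 3 (ring A, C4). This divides the molecule into two trisubstituted benzenes of similar size. The forward reaction needs only base-stable protecting groups.

**6 ⇒ 5 ⇒ 4, and 3 ⇒ 1 + 2.** Only O–C bonds are cut. In 4 the hydroxyl para to the acetyl group is the more acidic, so it takes the methoxymethyl group first and leaves O3 for allyl bromide 2. Compound 1 already has bromine, oxygen and methoxy where C8a, O7 and the C6 methoxy group are needed, so one allylation gives 3.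

## Roads not taken

**Alternative 1:** The cut runs through C4a–C8a, so ring A is built instead of bought. Thermolysis of a four-membered-ring precursor assembled on a squaric acid core would open it to a dienylketene. Its 6π-electrocyclisation and tautomerisation would give (R)-3-(allyloxy)-6-[3-(3,4-bis(methoxymethoxy)-2-prenylphenyl)-3-(tert-butyldimethylsilyloxy)propyl]-4-methoxy-2-prenylphenol A1.
- Merits: the order of additions to the four-carbon core fixes OMe at C6, oxygen at C7 and the prenyl group at C8 without any regiochemical question. Both prenyl groups travel in finished form, and the key step is neutral and thermal.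
- Weak points: ring A is an ordinary 1,2,4-trioxygenated benzene available as 1, so its construction is a long linear detour. The 2'-prenyl group and the carbinol stereocentre still need separate solutions before the key step. A1 is not yet a chroman: the silyl ether must be removed and the pyran closed at C2 by SN2 with inversion, at the carbon that ionises most easily. O7 must finally be deallylated with zerovalent palladium.
- Comparison: this road is better in the certainty of the ring A substitution pattern and in sparing an advanced intermediate 195 °C. The chosen plan sets against it purchased arenes with the oxygens in place, a ring closure (step 7) that never touches C2, and both side chains installed by the same two operations.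

**Alternative 2:** The cut is C4a–C5. Ring A would be folded from a chain of masked carbonyl groups already attached to the pyran ring. KN(SiMe3)2 would deprotonate C4a of a cyclic vinylogous ester, and the extended enolate would attack C5 with loss of methoxide. Tautomerisation would give (S)-2-[3,4-bis(methoxymethoxy)-2-prenylphenyl]-6-methoxy-8-prenylchroman-7-ol A2.
- Merits: A2 is one deprotection from 17, the C7 hydroxyl is formed free and distinct from O6, and no transition metal is needed.
- Weak points: the open-chain precursor must carry the future C6 methoxy group, the future C8 prenyl group and the C2 stereocentre. Its assembly is longer and much less familiar than the union of two benzenes. The strong base must select C4a among several acidic sites, and C- over O-cyclisation. The last step removes two methoxymethyl ethers with acid while both prenyl groups sit ortho to phenols, the situation most prone to 2,2-dimethylchroman formation.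
- Comparison: fewer protecting-group operations after the key step and a metal-free ring formation are real advantages. The chosen plan sets against them that its only acid step (step 9) precedes the prenyl groups, that its end-game is a basic methanolysis, and that each ring- and chain-forming step belongs to a familiar reaction class.

**Alternative 3:** The cut is C3=C4. Ring-closing metathesis of a diene made of a C4a vinyl group and a 1-arylallyl aryl ether would close the pyran ring as (S)-6-methoxy-7-(methoxymethoxy)-2-[3,4-bis(methoxymethoxy)-2-prenylphenyl]-8-prenyl-2H-chromene A3.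
- Merits: six-membered ring-closing metathesis with the second-generation Grubbs catalyst is dependable. The allylic ether could come from a catalytic enantioselective allylic etherification that forms O1–C2 and the stereocentre together, and the approach is convergent.
- Weak points: in A3, C2 is at once benzylic, allylic and oxygen-bound, and 2-aryl-2H-chromenes open reversibly by 6π-electrocycloreversion to quinone methides, a direct path to racemisation. The diene already holds two prenyl groups, so four alkenes compete for ruthenium. C3=C4 must then be saturated beside two trisubstituted alkenes, which excludes ordinary hydrogenation and leaves diimide-type reductions of imperfect selectivity. Three methoxymethyl ethers must finally be removed by acid next to the prenyl groups.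
- Comparison: this road reaches the heterocycle in fewer steps and sets C2 catalytically as the ether bond forms, which is more direct than reduction followed by coupling. The chosen plan sets against it a saturated, configurationally robust flavan throughout, and a metathesis substrate 14 whose only alkenes are two identical allyl termini, so no alkene ever has to be distinguished from another.

Key step: step 11

Assumption: compounds 1 and 4 are taken to be purchasable, and the stereodescriptor encoded in the target SMILES is read as (2S).

## Route

Step 1
Reactants: 1 2-bromo-4-hydroxy-5-methoxybenzaldehyde (6-bromovanillin); 2 allyl bromide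
Product: 3 4-(allyloxy)-2-bromo-5-methoxybenzaldehyde
Conditions: K2CO3, DMF, 50 °C
Reagents that add atoms: none
Why: Williamson ether synthesis: the phenoxide of 1 displaces bromide from 2 by SN2, and the aldehyde and the aryl bromide are inert under these conditions.

Step 2
Reactants: 4 1-(3,4-dihydroxyphenyl)ethan-1-one (3,4-dihydroxyacetophenone)
Product: 5 1-[3-hydroxy-4-(methoxymethoxy)phenyl]ethan-1-one
Conditions: MOMCl (1.05 equiv), K2CO3 (1.1 equiv), acetone, 0 °C → rt
Reagents that add atoms: chloromethyl methyl ether (MOMCl), COCCl
Why: Regioselective O-alkylation: the hydroxyl para to the acetyl group is the more acidic and is the one deprotonated by a single equivalent of base, so it takes the methoxymethyl group; minor bis-ether and regioisomer should be separable.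

Step 3
Reactants: 5 1-[3-hydroxy-4-(methoxymethoxy)phenyl]ethan-1-one; 2 allyl bromide
Product: 6 1-[3-(allyloxy)-4-(methoxymethoxy)phenyl]ethan-1-one
Conditions: K2CO3, DMF, 50 °C
Reagents that add atoms: none
Why: Williamson ether synthesis on the one remaining phenol; the acetal and the ketone are stable to carbonate.

Step 4
Reactants: 6 1-[3-(allyloxy)-4-(methoxymethoxy)phenyl]ethan-1-one; 3 4-(allyloxy)-2-bromo-5-methoxybenzaldehyde
Product: 8 (E)-3-[4-(allyloxy)-2-bromo-5-methoxyphenyl]-1-[3-(allyloxy)-4-(methoxymethoxy)phenyl]prop-2-en-1-one, via racemic aldol adduct 7 (not isolated)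
Conditions: KOH, EtOH/H2O, 0 °C → rt
Reagents that add atoms: none
Why: Claisen–Schmidt condensation: the enolate of methyl ketone 6 adds to the non-enolisable aldehyde 3 and the aldol 7 dehydrates by E1cB to the conjugated E-enone; ethers, acetal and aryl bromide are base-stable.

Step 5
Reactants: 8 (E)-3-[4-(allyloxy)-2-bromo-5-methoxyphenyl]-1-[3-(allyloxy)-4-(methoxymethoxy)phenyl]prop-2-en-1-one
Product: 9 3-[4-(allyloxy)-2-bromo-5-methoxyphenyl]-1-[3-(allyloxy)-4-(methoxymethoxy)phenyl]propan-1-one
Conditions: Cu(OAc)2 (5 mol %), 1,2-bis(diphenylphosphino)benzene (5 mol %), (EtO)2MeSiH (1.3 equiv), t-BuOH (2 equiv), toluene, 0 °C → rt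
Reagents that add atoms: none
Why: Copper hydride conjugate reduction: the phosphine-ligated CuH formed from Cu(OAc)2 and the silane delivers hydride to the β-carbon of the enone only, and t-BuOH protonates the copper enolate to release the ketone. Isolated terminal alkenes and the aryl bromide are not substrates for this hydride, which is why it replaces catalytic hydrogenation.

Step 6
Reactants: 9 3-[4-(allyloxy)-2-bromo-5-methoxyphenyl]-1-[3-(allyloxy)-4-(methoxymethoxy)phenyl]propan-1-one
Product: 10 (S)-3-[4-(allyloxy)-2-bromo-5-methoxyphenyl]-1-[3-(allyloxy)-4-(methoxymethoxy)phenyl]propan-1-ol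
Conditions: RuCl(p-cymene)[(S,S)-TsDPEN] (2 mol %), HCO2H/Et3N (5:2), EtOAc, 35 °C
Reagents that add atoms: none
Why: Noyori asymmetric transfer hydrogenation: hydride and proton pass from Ru–H/N–H to the ketone in an outer-sphere six-membered transition state in which the arene ligand holds ring B by a CH/π contact. The (S,S)-catalyst thereby delivers hydride to the Re face and should give the (S)-carbinol, the established sense for aryl alkyl ketones; no borane is present, so the allyl groups are safe.

Step 7
Reactants: 10 (S)-3-[4-(allyloxy)-2-bromo-5-methoxyphenyl]-1-[3-(allyloxy)-4-(methoxymethoxy)phenyl]propan-1-ol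
Product: 11 (S)-7-(allyloxy)-2-[3-(allyloxy)-4-(methoxymethoxy)phenyl]-6-methoxychroman
Conditions: CuI (10 mol %), 3,4,7,8-tetramethyl-1,10-phenanthroline (20 mol %), Cs2CO3 (2 equiv), toluene, 110 °C, argon
Reagents that add atoms: none
Why: Ullmann-type intramolecular C–O coupling: the caesium alkoxide binds monovalent copper, the aryl bromide is activated at the metal and the O1–C8a bond forms through a six-membered ring. No bond to C2 is made or broken, so the (S) configuration is carried into the chroman unchanged; the temperature is far below that needed for Claisen rearrangement of the allyl ethers.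

Step 8
Reactants: 11 (S)-7-(allyloxy)-2-[3-(allyloxy)-4-(methoxymethoxy)phenyl]-6-methoxychroman
Product: 12 (S)-8-allyl-2-[2-allyl-3-hydroxy-4-(methoxymethoxy)phenyl]-6-methoxychroman-7-ol
Conditions: N,N-diethylaniline, 195 °C, argon
Reagents that add atoms: none
Why: Double aromatic Claisen rearrangement ([3,3]-sigmatropic shift, then tautomerisation): the O7 allyl group can only end at C8 because C6 bears OMe, and the O3' allyl group at C2' because C4' bears oxygen. The amine solvent buffers the new phenols against acid-catalysed cyclisation, and the acetal on O4' keeps ring B from opening the C2–O1 bond through a quinone methide.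

Step 9
Reactants: 12 (S)-8-allyl-2-[2-allyl-3-hydroxy-4-(methoxymethoxy)phenyl]-6-methoxychroman-7-ol
Product: 13 (S)-8-allyl-2-(2-allyl-3,4-dihydroxyphenyl)-6-methoxychroman-7-ol
Conditions: HCl (cat.), MeOH, 40 °C, argon
Reagents that add atoms: none
Why: Acid-catalysed transacetalisation of the methoxymethyl ether to methanol; it is placed here because ortho-allylphenols resist acid-induced cyclisation far better than the later ortho-prenylphenols. Dilute acid and a short reaction time should spare the benzylic ether at C2.

Step 10
Reactants: 13 (S)-8-allyl-2-(2-allyl-3,4-dihydroxyphenyl)-6-methoxychroman-7-ol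
Product: 14 (S)-8-allyl-2-(2-allyl-3,4-diacetoxyphenyl)-6-methoxychroman-7-yl acetate
Conditions: Ac2O, pyridine, DMAP (cat.), CH2Cl2, rt
Reagents that add atoms: acetic anhydride, CC(=O)OC(C)=O
Why: DMAP-catalysed O-acylation of all three phenols, including the two hindered ones between an allyl group and an oxygen substituent; the triacetate is stable to air and no longer offers a free phenol or catechol to ruthenium.

Step 11
Reactants: 14 (S)-8-allyl-2-(2-allyl-3,4-diacetoxyphenyl)-6-methoxychroman-7-yl acetate; 15 2-methyl-2-butene
Product: 16 (S)-2-[3,4-diacetoxy-2-(3-methylbut-2-en-1-yl)phenyl]-6-methoxy-8-(3-methylbut-2-en-1-yl)chroman-7-yl acetate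
Conditions: second-generation Grubbs catalyst (10 mol %), 1,4-benzoquinone (20 mol %), 2-methyl-2-butene/CH2Cl2 (1:1), 40 °C, sealed tube
Reagents that add atoms: none
Why: Olefin cross-metathesis by the ruthenacyclobutane mechanism: the large excess of 15 converts the ruthenium benzylidene into isopropylidene and ethylidene species, [2+2] cycloaddition of the isopropylidene to a terminal CH=CH2 of 14 and cycloreversion give the ArCH2–CH=C(CH3)2 unit and a ruthenium methylidene, and 15 recaps the methylidene with release of propene. The closest known reaction type is the conversion of allylarenes and other terminal alkenes into prenyl groups by cross-metathesis with 2-methyl-2-butene. No ring is closed and no stereocentre is formed; the new alkenes carry two identical methyl groups, so no E/Z question arises, and C2 is remote from the reacting sites. The selectivity needed is cross- over self-metathesis with full conversion at both termini: 15 as co-solvent outnumbers 14 many times over, and the trisubstituted product alkenes are poor substrates for further metathesis, so each terminus is funnelled into the prenyl group and stays there. A crotyl terminus formed by ethylidene transfer is still a reactive disubstituted alkene and is carried on to the same product. Migration of the allyl double bond into conjugation, caused by ruthenium hydride decomposition products, is held back by 1,4-benzoquinone and the moderate temperature. The three acetates keep the phenols and the catechol, which could bind or reduce ruthenium, out of the reaction.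

Step 12
Reactants: 16 (S)-2-[3,4-diacetoxy-2-(3-methylbut-2-en-1-yl)phenyl]-6-methoxy-8-(3-methylbut-2-en-1-yl)chroman-7-yl acetate
Product: 17 (S)-2-[3,4-dihydroxy-2-(3-methylbut-2-en-1-yl)phenyl]-6-methoxy-8-(3-methylbut-2-en-1-yl)chroman-7-ol (CNP0214453.1)
Conditions: K2CO3 (cat.), degassed MeOH, 0 °C, argon; then aq. NH4Cl
Reagents that add atoms: none
Why: Base-catalysed transesterification (methanolysis) of the three aryl acetates; no acid touches the ortho-prenylphenols. Low temperature, short contact and exclusion of air should protect the catechol and keep the ring B phenoxide from opening the C2–O1 bond.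

## Compound list

1 | 2-bromo-4-hydroxy-5-methoxybenzaldehyde (6-bromovanillin) | O=Cc1cc(OC)c(O)cc1Br | starting material
2 | allyl bromide | C=CCBr | starting material
3 | 4-(allyloxy)-2-bromo-5-methoxybenzaldehyde | O=Cc1cc(OC)c(OCC=C)cc1Br | intermediate
4 | 1-(3,4-dihydroxyphenyl)ethan-1-one | CC(=O)c1ccc(O)c(O)c1 | starting material
5 | 1-[3-hydroxy-4-(methoxymethoxy)phenyl]ethan-1-one | CC(=O)c1ccc(OCOC)c(O)c1 | intermediate
6 | 1-[3-(allyloxy)-4-(methoxymethoxy)phenyl]ethan-1-one | CC(=O)c1ccc(OCOC)c(OCC=C)c1 | intermediate
7 | 3-[4-(allyloxy)-2-bromo-5-methoxyphenyl]-1-[3-(allyloxy)-4-(methoxymethoxy)phenyl]-3-hydroxypropan-1-one (racemic, not isolated) | O=C(CC(O)c1cc(OC)c(OCC=C)cc1Br)c1ccc(OCOC)c(OCC=C)c1 | intermediate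
8 | (E)-3-[4-(allyloxy)-2-bromo-5-methoxyphenyl]-1-[3-(allyloxy)-4-(methoxymethoxy)phenyl]prop-2-en-1-one | O=C(/C=C/c1cc(OC)c(OCC=C)cc1Br)c1ccc(OCOC)c(OCC=C)c1 | intermediate
9 | 3-[4-(allyloxy)-2-bromo-5-methoxyphenyl]-1-[3-(allyloxy)-4-(methoxymethoxy)phenyl]propan-1-one | O=C(CCc1cc(OC)c(OCC=C)cc1Br)c1ccc(OCOC)c(OCC=C)c1 | intermediate
10 | (S)-3-[4-(allyloxy)-2-bromo-5-methoxyphenyl]-1-[3-(allyloxy)-4-(methoxymethoxy)phenyl]propan-1-ol | O[C@H](c1ccc(OCOC)c(OCC=C)c1)CCc1cc(OC)c(OCC=C)cc1Br | intermediate
11 | (S)-7-(allyloxy)-2-[3-(allyloxy)-4-(methoxymethoxy)phenyl]-6-methoxychroman | COc1cc2c(cc1OCC=C)O[C@H](c1ccc(OCOC)c(OCC=C)c1)CC2 | intermediate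
12 | (S)-8-allyl-2-[2-allyl-3-hydroxy-4-(methoxymethoxy)phenyl]-6-methoxychroman-7-ol | COc1cc2c(c(CC=C)c1O)O[C@H](c1ccc(OCOC)c(O)c1CC=C)CC2 | intermediate
13 | (S)-8-allyl-2-(2-allyl-3,4-dihydroxyphenyl)-6-methoxychroman-7-ol | COc1cc2c(c(CC=C)c1O)O[C@H](c1ccc(O)c(O)c1CC=C)CC2 | intermediate
14 | (S)-8-allyl-2-(2-allyl-3,4-diacetoxyphenyl)-6-methoxychroman-7-yl acetate | COc1cc2c(c(CC=C)c1OC(C)=O)O[C@H](c1ccc(OC(C)=O)c(OC(C)=O)c1CC=C)CC2 | intermediate
15 | 2-methyl-2-butene | CC=C(C)C | starting material
16 | (S)-2-[3,4-diacetoxy-2-(3-methylbut-2-en-1-yl)phenyl]-6-methoxy-8-(3-methylbut-2-en-1-yl)chroman-7-yl acetate | COc1cc2c(c(CC=C(C)C)c1OC(C)=O)O[C@H](c1ccc(OC(C)=O)c(OC(C)=O)c1CC=C(C)C)CC2 | intermediate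
17 | (S)-2-[3,4-dihydroxy-2-(3-methylbut-2-en-1-yl)phenyl]-6-methoxy-8-(3-methylbut-2-en-1-yl)chroman-7-ol | COc1cc2c(c(CC=C(C)C)c1O)O[C@H](c1ccc(O)c(O)c1CC=C(C)C)CC2 | target

## Step count and least certain steps

Total step count: 12. Longest linear sequence: 11 steps (from 4 through steps 2 to 12; step 1 supplies the second fragment).

**Step 11 (key step).** What may go wrong: incomplete exchange at one of the two termini; migration of an allyl double bond into conjugation by ruthenium hydride species, followed by metathesis of the propenyl group with loss of one carbon; and homodimerisation if 15 is lost by evaporation. Fallback, setting out from 12 and avoiding metathesis: the two free phenols of 12 are converted into methoxymethyl ethers (MOMCl, i-Pr2NEt, CH2Cl2) to give (S)-8-allyl-2-[2-allyl-3,4-bis(methoxymethoxy)phenyl]-6-methoxy-7-(methoxymethoxy)chroman F1. Lemieux–Johnson cleavage of both terminal alkenes (OsO4 cat., NaIO4, 2,6-lutidine, dioxane/H2O) should give the dialdehyde (S)-2-[3,4-bis(methoxymethoxy)-2-(2-oxoethyl)phenyl]-6-methoxy-7-(methoxymethoxy)-8-(2-oxoethyl)chroman F2. Twofold Wittig olefination with the ylide from isopropyltriphenylphosphonium iodide and n-BuLi in THF then installs both isopropylidene caps to give (S)-2-[3,4-bis(methoxymethoxy)-2-(3-methylbut-2-en-1-yl)phenyl]-6-methoxy-7-(methoxymethoxy)-8-(3-methylbut-2-en-1-yl)chroman F3. Brief exposure to dilute HCl in methanol at room temperature removes the three acetals and rejoins the route at 17.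

**Step 7.** What may go wrong: slow activation of the electron-rich aryl bromide (para to OMe) at copper, so that protodebromination or oxidation of the benzylic alkoxide competes with ring closure. Fallback, setting out from 9 and closing the ring at C2 instead: transfer hydrogenation with the enantiomeric catalyst RuCl(p-cymene)[(R,R)-TsDPEN] gives (R)-3-[4-(allyloxy)-2-bromo-5-methoxyphenyl]-1-[3-(allyloxy)-4-(methoxymethoxy)phenyl]propan-1-ol F4. Deprotonation and bromine–lithium exchange (n-BuLi, 2.2 equiv, THF, −78 °C), trapping with B(OMe)3 and oxidation with H2O2/NaOH convert the bromide into the phenol (R)-5-(allyloxy)-2-{3-[3-(allyloxy)-4-(methoxymethoxy)phenyl]-3-hydroxypropyl}-4-methoxyphenol F5. Mitsunobu cyclodehydration (PPh3, DIAD, toluene, 0 °C) closes C2–O1 with inversion and rejoins the route at 11. Here the benzylic ionisation discussed above must be watched by checking the enantiomeric purity of 11.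

**Step 8.** What may go wrong: rearrangement on ring B by way of the blocked ortho carbon C4' and onward migration to the para carbon C6', giving a positional isomer, and thermal damage during prolonged heating. Fallback, setting out from 11 and replacing the sigmatropic shift by phenoxide C-alkylation: both allyl ethers are cleaved with zerovalent palladium (Pd(PPh3)4 cat., morpholine, THF, rt) to give (S)-2-[3-hydroxy-4-(methoxymethoxy)phenyl]-6-methoxychroman-7-ol F6. Its disodium salt (NaH, toluene) is alkylated with 2 under the non-polar, heterogeneous conditions that favour ortho C-allylation, again at C8 and C2' as the only free ortho carbons. This rejoins the route at 12, and material allylated on oxygen is simply 11 or a precursor of it and can be recycled.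

**Step 5.** What may go wrong: further 1,2-reduction of the product ketone by excess copper hydride, or competing reduction of the carbonyl group before the alkene. Fallback, setting out from 3 and building the saturated chain without an enone: NaBH4 in methanol gives [4-(allyloxy)-2-bromo-5-methoxyphenyl]methanol F7, and PBr3 in CH2Cl2 gives 4-(allyloxy)-2-bromo-5-methoxybenzyl bromide F8. Alkylation of the lithium enolate of 6 (LiN(SiMe3)2, THF, −78 °C → 0 °C, enolate in excess to limit double alkylation) with F8 forms the C3–C4 bond directly and rejoins the route at 9.

## Further compounds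

F1 | step 11 | (S)-8-allyl-2-[2-allyl-3,4-bis(methoxymethoxy)phenyl]-6-methoxy-7-(methoxymethoxy)chroman | COc1cc2c(c(CC=C)c1OCOC)O[C@H](c1ccc(OCOC)c(OCOC)c1CC=C)CC2
F2 | step 11 | (S)-2-[3,4-bis(methoxymethoxy)-2-(2-oxoethyl)phenyl]-6-methoxy-7-(methoxymethoxy)-8-(2-oxoethyl)chroman | COc1cc2c(c(CC=O)c1OCOC)O[C@H](c1ccc(OCOC)c(OCOC)c1CC=O)CC2
F3 | step 11 | (S)-2-[3,4-bis(methoxymethoxy)-2-(3-methylbut-2-en-1-yl)phenyl]-6-methoxy-7-(methoxymethoxy)-8-(3-methylbut-2-en-1-yl)chroman | COc1cc2c(c(CC=C(C)C)c1OCOC)O[C@H](c1ccc(OCOC)c(OCOC)c1CC=C(C)C)CC2
F4 | step 7 | (R)-3-[4-(allyloxy)-2-bromo-5-methoxyphenyl]-1-[3-(allyloxy)-4-(methoxymethoxy)phenyl]propan-1-ol | O[C@@H](c1ccc(OCOC)c(OCC=C)c1)CCc1cc(OC)c(OCC=C)cc1Br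
F5 | step 7 | (R)-5-(allyloxy)-2-{3-[3-(allyloxy)-4-(methoxymethoxy)phenyl]-3-hydroxypropyl}-4-methoxyphenol | O[C@@H](c1ccc(OCOC)c(OCC=C)c1)CCc1cc(OC)c(OCC=C)cc1O
F6 | step 8 | (S)-2-[3-hydroxy-4-(methoxymethoxy)phenyl]-6-methoxychroman-7-ol | COc1cc2c(cc1O)O[C@H](c1ccc(OCOC)c(O)c1)CC2
F7 | step 5 | [4-(allyloxy)-2-bromo-5-methoxyphenyl]methanol | OCc1cc(OC)c(OCC=C)cc1Br
F8 | step 5 | 4-(allyloxy)-2-bromo-5-methoxybenzyl bromide | BrCc1cc(OC)c(OCC=C)cc1Br
A1 | alternative 1 | (R)-3-(allyloxy)-6-[3-(3,4-bis(methoxymethoxy)-2-prenylphenyl)-3-(tert-butyldimethylsilyloxy)propyl]-4-methoxy-2-prenylphenol | COc1cc(CC[C@@H](O[Si](C)(C)C(C)(C)C)c2ccc(OCOC)c(OCOC)c2CC=C(C)C)c(O)c(CC=C(C)C)c1OCC=C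
A2 | alternative 2 | (S)-2-[3,4-bis(methoxymethoxy)-2-prenylphenyl]-6-methoxy-8-prenylchroman-7-ol | COc1cc2c(c(CC=C(C)C)c1O)O[C@H](c1ccc(OCOC)c(OCOC)c1CC=C(C)C)CC2
A3 | alternative 3 | (S)-6-methoxy-7-(methoxymethoxy)-2-[3,4-bis(methoxymethoxy)-2-prenylphenyl]-8-prenyl-2H-chromene | COc1cc2c(c(CC=C(C)C)c1OCOC)O[C@H](c1ccc(OCOC)c(OCOC)c1CC=C(C)C)C=C2
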